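Assumptions: compounds 1, 2, 6, 9, 13 and 17 are catalogue chemicals. Comments use germacrane numbering (lactone O on C6, tiglate on C8, carbinol C10, ketone C3). Bulk reagents and catalysts (I2, TBHP, Zn and so on) are not numbered.

## Retrosynthetic overview
1. The C3 ketone comes from oxidation of a bis-allylic alcohol. The ten-membered ring is closed last, by intramolecular Nozaki–Hiyama–Kishi (NHK) coupling at C3–C4 of a (Z)-vinyl iodide and an (E)-enal.
2. The 8β-tiglate comes from Mitsunobu inversion of the 8-epi carbinol. A ring-locked allylzinc can only give the 7,8-anti adduct, but the target is 7,8-syn.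
3. The C7–C8 bond and the α-methylene lactone come from a Zn-Barbier SE2′ allylation of aldehyde 15 with bromomethylbutenolide 8. C6 controls C7.
4. Compound 8 comes from acrolein and propynyl-MgBr (lipase resolution sets C6, Red-Al/I2 sets 4Z, then RCM). Compound 15 comes from enynol 9 (Sharpless epoxidation sets C10, then Red-Al, Lindlar, cross-metathesis).
5. Ring order: butenolide (RCM), then trans-α-methylene-γ-butyrolactone (Barbier), then the cyclodecadiene (NHK).

## Fragment A (C4–C7, C11–C13, C15)

**Step 1**
Reactants: 1 acrolein; 2 1-propynylmagnesium bromide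
Product: 3 (±)-hex-1-en-4-yn-3-ol
Conditions: THF, −78 → 0 °C; aq NH4Cl
Reagents that add atoms: 1-propynylmagnesium bromide, CC#C[Mg]Br
Why: Grignard 1,2-addition to the enal gives the vinyl/propynyl carbinol (carbinol carbon = C6), racemic at this stage.

**Step 2**
Reactants: 3
Product: 4 (S)-hex-1-en-4-yn-3-ol
Conditions: Novozym 435, vinyl acetate, MTBE, rt, stop at about 55 % conversion; separate the (R)-acetate
Reagents that add atoms: none
Why: In this lipase kinetic resolution (Kazlauskas rule, propynyl = large group, vinyl = medium group) the (R)-alcohol is acetylated and (S)-4 is recovered, which sets C6.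

**Step 3**
Reactants: 4
Product: 5 (3S,4Z)-5-iodohexa-1,4-dien-3-ol
Conditions: Red-Al, THF, 0 °C → rt; EtOAc quench; I2, −78 → 0 °C
Reagents that add atoms: iodine, II
Why: Hydroxyl-directed trans-hydroalumination puts Al on the distal alkyne carbon, cis to C6, and iodinolysis with retention gives only the (Z)-iodide (the future 4Z olefin) without touching C6.

**Step 4**
Reactants: 5; 6 2-(bromomethyl)acrylic acid
Product: 7 (3S,4Z)-5-iodohexa-1,4-dien-3-yl 2-(bromomethyl)prop-2-enoate
Conditions: DIC, DMAP (5 mol %), CH2Cl2, 0 °C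
Reagents that add atoms: 2-(bromomethyl)acrylic acid, C=C(CBr)C(=O)O
Why: Steglich esterification at O leaves the C6–O bond intact, and cold conditions with little DMAP avoid SN2′ attack on the allylic bromide.

**Step 5**
Reactants: 7
Product: 8 (5S)-3-(bromomethyl)-5-[(Z)-2-iodoprop-1-enyl]furan-2(5H)-one
Conditions: Grubbs II (5 mol %), CH2Cl2 (5 mM), 40 °C
Reagents that add atoms: none
Why: Ring-closing metathesis of the vinyl group with the 1,1-disubstituted acrylate forms the butenolide, while the trisubstituted vinyl iodide and the allylic bromide are inert.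

## Fragment B (C1–C3, C8–C10, C14)

**Step 6**
Reactants: 9 (E)-3-methylpent-2-en-4-yn-1-ol
Product: 10 [(2S,3S)-3-ethynyl-3-methyloxiran-2-yl]methanol
Conditions: Ti(OiPr)4 (10 mol %), L-(+)-DET, TBHP, 4 Å MS, CH2Cl2, −20 °C
Reagents that add atoms: tert-butyl hydroperoxide, CC(C)(C)OO
Why: Sharpless asymmetric epoxidation with L-(+)-tartrate gives the (2S,3S)-epoxide (same facial sense as geraniol), which fixes the C10–O stereocentre.

**Step 7**
Reactants: 10
Product: 11 (R)-3-methylpent-4-yne-1,3-diol
Conditions: Red-Al, THF, −20 → 0 °C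
Reagents that add atoms: none
Why: Alkoxide-directed hydride delivery opens the 2,3-epoxy alcohol at C2 because C3 is fully substituted, the C10–O bond is retained, and any over-reduced alkyne is simply compound 12.

**Step 8**
Reactants: 11
Product: 12 (R)-3-methylpent-4-ene-1,3-diol
Conditions: H2 (1 atm), Lindlar catalyst, quinoline, EtOAc, rt
Reagents that add atoms: none
Why: Lindlar semihydrogenation of the terminal ethynyl carbinol stops at the vinyl carbinol.

**Step 9**
Reactants: 12; 13 acrolein diethyl acetal
Product: 14 (3R,4E)-6,6-diethoxy-3-methylhex-4-ene-1,3-diol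
Conditions: 13 (3 equiv), Hoveyda–Grubbs II (5 mol %), CH2Cl2, 40 °C
Reagents that add atoms: 3,3-diethoxyprop-1-ene, C=CC(OCC)OCC
Why: Olefin cross-metathesis of the free tertiary allylic alcohol gives the E-alkene, and it is run here because after step 11 the vinyl group and the α-methylene would ring-close to a cyclohexene.

**Step 10**
Reactants: 14
Product: 15 (3R,4E)-6,6-diethoxy-3-hydroxy-3-methylhex-4-enal
Conditions: DMP, NaHCO3, CH2Cl2, 0 °C; use at once
Reagents that add atoms: none
Why: Buffered Dess–Martin oxidation touches only the primary alcohol, and the neutral medium avoids acetal loss, retro-aldol and dehydration.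

## Union and endgame

**Step 11**
Reactants: 8 (1.5 equiv); 15
Product: 16 (4R,5S)-4-[(1S,3R,4E)-6,6-diethoxy-1,3-dihydroxy-3-methylhex-4-enyl]-5-[(Z)-2-iodoprop-1-enyl]-3-methylideneoxolan-2-one
Conditions: Zn dust, THF/sat. aq NH4Cl, 0 °C → rt
Reagents that add atoms: none
Why: In this Barbier SE2′ allylation the allylzinc attacks through C7 anti to the C6 alkenyl group (trans lactone, C7 set), and the ring-locked E-type Zimmerman–Traxler chair gives the 7,8-anti carbinol, which is the 8-epi (8S) alcohol.

**Step 12**
Reactants: 16; 17 tiglic acid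
Product: 18 (1R,3R,4E)-6,6-diethoxy-3-hydroxy-1-{(2S,3R)-2-[(Z)-2-iodoprop-1-enyl]-4-methylidene-5-oxooxolan-3-yl}-3-methylhex-4-enyl (E)-2-methylbut-2-enoate
Conditions: PPh3/DIAD (betaine pre-formed), 17 (3 equiv), toluene, 0 °C → rt
Reagents that add atoms: tiglic acid, C/C=C(\C)C(=O)O
Why: Mitsunobu esterification installs the tiglate with clean SN2 inversion (8S → 8R), the tertiary C10–OH cannot be activated, and the tiglate keeps its E geometry.

**Step 13**
Reactants: 18
Product: 19 (1R,3R,4E)-3-hydroxy-1-{(2S,3R)-2-[(Z)-2-iodoprop-1-enyl]-4-methylidene-5-oxooxolan-3-yl}-3-methyl-6-oxohex-4-enyl (E)-2-methylbut-2-enoate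
Conditions: PPTS (cat.), acetone/H2O 10:1, rt
Reagents that add atoms: water, O
Why: Mild acetal hydrolysis releases the (E)-enal, and the E geometry prevents lactol formation with the C10–OH.

**Step 14**
Reactants: 19
Product: 20 (3aR,4R,6R,7E,10Z,11aR)-6,9-dihydroxy-6,10-dimethyl-3-methylidene-2-oxo-2,3,3a,4,5,6,9,11a-octahydrocyclodeca[b]furan-4-yl tiglate (C3 epimers)
Conditions: CrCl2 (15 equiv), NiCl2 (about 1 wt %), DMSO, 2 mM, rt
Reagents that add atoms: none
Why: Intramolecular Nozaki–Hiyama–Kishi coupling adds the alkenylchromium 1,2 to the enal with retention of the Z geometry, it tolerates the lactone, the ester and the free OH, and the new C3 stereocentre is erased in the next step.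

**Step 15**
Reactants: 20
Product: 21 eupaheliangolide A
Conditions: DMP, NaHCO3, CH2Cl2, 0 °C
Reagents that add atoms: none
Why: Dess–Martin oxidation turns both C3 epimers of the bis-allylic alcohol into the cross-conjugated dienone, and the tertiary C10–OH cannot be oxidised.

## Compound list
| No. | Name | SMILES | Role |
|---|---|---|---|
| 1 | acrolein | C=CC=O | starting material |
| 2 | 1-propynylmagnesium bromide | CC#C[Mg]Br | starting material |
| 3 | (±)-hex-1-en-4-yn-3-ol | C=CC(O)C#CC | intermediate |
| 4 | (S)-hex-1-en-4-yn-3-ol | C=C[C@H](O)C#CC | intermediate |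
| 5 | (3S,4Z)-5-iodohexa-1,4-dien-3-ol | C=C[C@H](O)/C=C(/C)I | intermediate |
| 6 | 2-(bromomethyl)acrylic acid | C=C(CBr)C(=O)O | starting material |
| 7 | bromomethacrylate ester of 5 | C=C(CBr)C(=O)O[C@H](/C=C(/C)I)C=C | intermediate |
| 8 | (5S)-3-(bromomethyl)-5-[(Z)-2-iodoprop-1-enyl]furan-2(5H)-one | O=C1O[C@H](/C=C(/C)I)C=C1CBr | intermediate |
| 9 | (E)-3-methylpent-2-en-4-yn-1-ol | C#C/C(C)=C/CO | starting material |
| 10 | [(2S,3S)-3-ethynyl-3-methyloxiran-2-yl]methanol | OC[C@@H]1O[C@@]1(C)C#C | intermediate |
| 11 | (R)-3-methylpent-4-yne-1,3-diol | OCC[C@@](C)(O)C#C | intermediate |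
| 12 | (R)-3-methylpent-4-ene-1,3-diol | OCC[C@@](C)(O)C=C | intermediate |
| 13 | acrolein diethyl acetal | C=CC(OCC)OCC | starting material |
| 14 | (3R,4E)-6,6-diethoxy-3-methylhex-4-ene-1,3-diol | OCC[C@@](C)(O)/C=C/C(OCC)OCC | intermediate |
| 15 | (3R,4E)-6,6-diethoxy-3-hydroxy-3-methylhex-4-enal | O=CC[C@@](C)(O)/C=C/C(OCC)OCC | intermediate |
| 16 | Barbier adduct (8-epi carbinol) | C=C1C(=O)O[C@H](/C=C(/C)I)[C@H]1[C@@H](O)C[C@@](C)(O)/C=C/C(OCC)OCC | intermediate |
| 17 | tiglic acid | C/C=C(\C)C(=O)O | starting material |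
| 18 | 8β-tiglate acetal | C=C1C(=O)O[C@H](/C=C(/C)I)[C@H]1[C@H](OC(=O)/C(C)=C/C)C[C@@](C)(O)/C=C/C(OCC)OCC | intermediate |
| 19 | iodo-enal (seco compound) | C=C1C(=O)O[C@H](/C=C(/C)I)[C@H]1[C@H](OC(=O)/C(C)=C/C)C[C@@](C)(O)/C=C/C=O | intermediate |
| 20 | macrocyclic C3 alcohol (epimers) | C=C1C(=O)O[C@@H]2/C=C(/C)C(O)/C=C/[C@](C)(O)C[C@@H](OC(=O)/C(C)=C/C)[C@@H]12 | intermediate |
| 21 | eupaheliangolide A (6R,7R,8R,10R; 1E,4Z) | C=C1C(=O)O[C@@H]2/C=C(/C)C(=O)/C=C/[C@](C)(O)C[C@@H](OC(=O)/C(C)=C/C)[C@@H]12 | target |

## Summary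
**Total steps:** 15.
**Longest linear sequence:** 10 (steps 1–5 then 11–15; the branch through steps 6–10 is the same length).

**Three steps most likely to fail**
1. **Step 12, Mitsunobu inversion at the α-branched C8.** Elimination to the 7,8-ene, oxetane formation or no reaction are all possible.
   - Fallback: remove the need for inversion by changing how the C7–C8 bond is made.
   - Convert 8 into the allyl-tributylstannane and add it to the 10-O-TES ether of 15 with BF3·OEt2. The open, antiperiplanar transition state gives the 7,8-syn adduct, which is the 8R carbinol.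
   - Esterify with retention (Yamaguchi, tiglic acid). Any 8R isomer formed in step 11 can be converged in the same way.
2. **Step 14, NHK closure of the ten-membered ring.** Oligomerisation and Ni-mediated cyclisation of the vinyl metal onto the methylene lactone are the main threats.
   - Fallback: reverse the order of the two C–C couplings.
   - Join C3–C4 first by an intermolecular NHK, carrying C13 as CH2OTBS.
   - Unmask the bromide and the C8 aldehyde, then close the ring at C7–C8 by intramolecular Zn or CrCl2 Barbier allylation.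
3. **Step 9, cross-metathesis of the hindered tertiary allylic alcohol with the acrolein acetal.**
   - Fallback: a metathesis-free route to 15.
   - A Wittig reaction of 2,2-diethoxyacetaldehyde with acetonylidene-triphenylphosphorane gives (E)-5,5-diethoxypent-3-en-2-one.
   - BINOL-catalysed asymmetric allylboration of that ketone sets C10.
   - Selective OsO4/NaIO4 cleavage of the terminal alkene gives the C8 aldehyde.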